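**Strategy**

The target is cut at the CH2 bridge: ring A carbon C4, its methylene and the cis-related C2'–CH2/C1'–O pair of cyclopentane ring B are traced back to a 2-methylene trione, formaldehyde and a 1-methylcyclopentene. The feature exploited is that O5–C5=C4–CH2 of ring A is a latent 1-oxadiene and that the tertiary oxygen on C1' lies cis to the CH2 on C2'. One Knoevenagel/hetero-Diels–Alder operation therefore forms C4–CH2, CH2–C2' and O–C1' with both new stereocentres, through a temporary dihydropyran that hydroxide later opens. The precursors are the gem-diprenyl acyl trione, paraformaldehyde and an (S)-3-substituted 1-methylcyclopentene whose isopropenyl group is masked as a dioxolane-protected acetyl group.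

Key step: step 7

Atom labels: ring A is numbered as in the name of 19 (C1 ketone, C2 acyl, C3 and C5 enol carbons, C4 bearing the CH2 bridge, C6 diprenylated); ring B is C1' (C–OH), C2' (CH bearing the bridge), C3' (CH bearing isopropenyl).

In step 1 whichever enantiomer of the ferrocenyl diphosphine delivers the (S)-adduct is used.

**Route**

Step 1
Reactants: 1 cyclopent-2-en-1-one; 2 isopropenylmagnesium bromide
Product: 4 (S)-3-(prop-1-en-2-yl)cyclopent-1-en-1-yl trifluoromethanesulfonate, via bromomagnesium enolate 3 (not isolated)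
Conditions: CuBr·SMe2 (5 mol %), 1-[2-(diphenylphosphino)ferrocenyl]ethyldicyclohexylphosphine (Josiphos, 6 mol %) of the appropriate hand, t-BuOMe, −78 °C; then N-(5-chloropyridin-2-yl)-bis(trifluoromethanesulfonimide), THF, −78 to 0 °C; aq. NH4Cl
Reagents that add atoms: N-(5-chloropyridin-2-yl)-bis(trifluoromethanesulfonimide) (Comins' reagent), O=S(=O)(N(c1ccc(Cl)cn1)S(=O)(=O)C(F)(F)F)C(F)(F)F
Why: Copper-catalysed asymmetric conjugate addition of a Grignard reagent to a cyclic enone under a chiral ferrocenyl diphosphine should set C3' by enantioface-selective transfer of the isopropenyl group, and O-sulfonylation of the regiodefined magnesium enolate 3 in the same flask (Comins triflation) fixes the double bond between the future C1' and C2'.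

Step 2
Reactants: 4 (S)-3-(prop-1-en-2-yl)cyclopent-1-en-1-yl trifluoromethanesulfonate
Product: 6 (S)-3-acetylcyclopent-1-en-1-yl trifluoromethanesulfonate, via secondary ozonide 5 (not isolated)
Conditions: O3, CH2Cl2, −78 °C (Sudan red 7B end-point); then PPh3, −78 °C to rt
Reagents that add atoms: ozone, [O-][O+]=O
Why: Ozonolysis with reductive work-up, in which electrophilic ozone should attack the electron-rich 1,1-disubstituted alkene far faster than the sulfonate-deactivated enol double bond, while the cold, neutral conditions leave the allylic stereocentre beside the new ketone untouched (no new stereocentre).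

Step 3
Reactants: 6 (S)-3-acetylcyclopent-1-en-1-yl trifluoromethanesulfonate
Product: 7 (S)-3-(2-methyl-1,3-dioxolan-2-yl)cyclopent-1-en-1-yl trifluoromethanesulfonate
Conditions: (TMSOCH2)2, TMSOTf (2 mol %), CH2Cl2, −78 °C; pyridine quench
Reagents that add atoms: 1,2-bis(trimethylsilyloxy)ethane, C[Si](C)(C)OCCO[Si](C)(C)C
Why: Noyori ketalisation is aprotic and runs at −78 °C, so the beta,gamma-unsaturated ketone should be protected without enolisation toward C3', which avoids racemisation and double-bond migration (no new stereocentre).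

Step 4
Reactants: 7 (S)-3-(2-methyl-1,3-dioxolan-2-yl)cyclopent-1-en-1-yl trifluoromethanesulfonate
Product: 8 (S)-2-methyl-2-(3-methylcyclopent-2-en-1-yl)-1,3-dioxolane
Conditions: MeMgBr, Fe(acac)3 (5 mol %), THF–NMP, −30 to 0 °C
Reagents that add atoms: methylmagnesium bromide, C[Mg]Br
Why: Iron-catalysed Kumada-type cross-coupling of an alkenyl triflate with a Grignard reagent replaces the triflate by methyl without moving the double bond, tolerates the ketal and does not involve the C3' stereocentre.

Step 5
Reactants: 9 phloroglucinol; 10 isovaleryl chloride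
Product: 11 3-methyl-1-(2,4,6-trihydroxyphenyl)butan-1-one
Conditions: AlCl3 (3 equiv), PhNO2, 65 °C; aq. HCl
Reagents that add atoms: none
Why: Friedel–Crafts C-acylation of the symmetrical, threefold-activated arene should stop after one acyl group because the aluminium-chelated product is deactivated (no stereocentre).

Step 6
Reactants: 11 3-methyl-1-(2,4,6-trihydroxyphenyl)butan-1-one; 12 prenyl bromide
Product: 13 3,5-dihydroxy-2-(3-methylbutanoyl)-6,6-bis(3-methylbut-2-en-1-yl)cyclohexa-2,4-dien-1-one
Conditions: 12 (2.1 equiv), NaOMe (3 equiv), MeOH, 0 °C to rt; chromatography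
Reagents that add atoms: none
Why: Base-mediated double C-prenylation of the acylphloroglucinol polyanion, with the second alkylation entering the already prenylated carbon (alkylative dearomatisation, the established entry to gem-dialkyl acyl triones of the filicinic acid type), should leave C4–H between two enol carbons once the aromatic 3,5-diprenyl isomer is removed by chromatography (no stereocentre).

Step 7
Reactants: 13 3,5-dihydroxy-2-(3-methylbutanoyl)-6,6-bis(3-methylbut-2-en-1-yl)cyclohexa-2,4-dien-1-one; 14 formaldehyde (used as paraformaldehyde); 8 (S)-2-methyl-2-(3-methylcyclopent-2-en-1-yl)-1,3-dioxolane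
Product: 16 (1S,3aS,9aR)-6-hydroxy-3a-methyl-1-(2-methyl-1,3-dioxolan-2-yl)-7-(3-methylbutanoyl)-5,5-bis(3-methylbut-2-en-1-yl)-1,2,3,3a,9,9a-hexahydrocyclopenta[b]chromen-8(5H)-one, via 2-methylene trione 15 (not isolated)
Conditions: (CH2O)n (3 equiv), NaOAc (1 equiv), AcOH (0.5 equiv), 8 (2.5 equiv), 1,4-dioxane, 90 °C, sealed tube; 13 added over 3 h
Reagents that add atoms: none
Why: Knoevenagel condensation of formaldehyde at C4 of 13, the only ring carbon that carries hydrogen between two enolised carbonyls, gives after loss of water the electron-poor 2-methylene trione 15, which should react as a 1-oxadiene with the trisubstituted alkene of 8 in an asynchronous inverse-electron-demand hetero-Diels–Alder reaction; the closest known type is the three-component Knoevenagel/hetero-Diels–Alder reaction of cyclic triketones, formaldehyde and terpene alkenes. The dihydropyran closes by intermolecular [4+2] cycloaddition, the CH2 terminus bonding to the hydrogen-bearing C2' and the carbonyl oxygen to the methyl-bearing C1', where positive charge develops in the transition state. C2' is set by approach of 15 to the alkene face opposite the dioxolanyl group on the neighbouring C3', and C1' follows from the suprafacial addition, so oxygen and CH2 end up cis on ring B and the CH2 trans to the C3' substituent. The step needs chemoselectivity for 8 over the prenyl chains and over Michael addition of a second molecule of 13 to 15, which is sought by keeping the more nucleophilic cyclic alkene in excess and adding 13 slowly. A free isopropenyl group would compete as dienophile and is therefore carried as the ketal, which the buffered medium should leave intact. Compound 16 is written as the regioisomer closed through the oxygen next to the diprenylated carbon; the isomer closed through the other flanking carbonyl would converge on the same product in step 10.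

Step 8
Reactants: 16 cis-fused pyran adduct with dioxolane
Product: 17 (1S,3aS,9aR)-1-acetyl-6-hydroxy-3a-methyl-7-(3-methylbutanoyl)-5,5-bis(3-methylbut-2-en-1-yl)-1,2,3,3a,9,9a-hexahydrocyclopenta[b]chromen-8(5H)-one
Conditions: PPTS (0.2 equiv), acetone–H2O (10:1), 45 °C
Reagents that add atoms: water, O
Why: Acid-catalysed ketal hydrolysis with pyridinium tosylate, which should be too weak to ionise the tertiary C–O bond of the pyran or to cyclise the prenyl groups; the acetyl-bearing carbon stays trans to its neighbour, the thermodynamically preferred arrangement, so no stereocentre is at risk.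

Step 9
Reactants: 17 methyl ketone
Product: 18 (1S,3aS,9aR)-6-hydroxy-3a-methyl-7-(3-methylbutanoyl)-5,5-bis(3-methylbut-2-en-1-yl)-1-(prop-1-en-2-yl)-1,2,3,3a,9,9a-hexahydrocyclopenta[b]chromen-8(5H)-one
Conditions: Ph3PCH3Br (4 equiv), KOtBu (4 equiv), THF, 0 °C to rt; aq. NaH2PO4
Reagents that add atoms: methylenetriphenylphosphorane (made in the flask from Ph3PCH3Br and KOtBu), C=P(c1ccccc1)(c1ccccc1)c1ccccc1
Why: Wittig methylenation, in which the first equivalent of ylide deprotonates the acidic enol so that the ring and acyl carbonyls are shielded as an enolate and the vinylogous-ester carbonyl is unreactive, leaving the methyl ketone as the only carbonyl that should be converted (no new stereocentre).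

Step 10
Reactants: 18 isopropenyl pyran
Product: 19 3,5-dihydroxy-4-{[(1R,2S,5S)-2-hydroxy-2-methyl-5-(prop-1-en-2-yl)cyclopentyl]methyl}-2-(3-methylbutanoyl)-6,6-bis(3-methylbut-2-en-1-yl)cyclohexa-2,4-dien-1-one
Conditions: LiOH (10 equiv), H2O–1,4-dioxane (1:1), argon, 80 °C; then 1 M HCl to pH 4, 0 °C
Reagents that add atoms: lithium hydroxide, [Li+].[OH-]
Why: Alkaline addition–elimination at a vinylogous ester (the ring opening known for dihydropyran-fused enol ethers of cyclic 1,3-diones such as the lapachones), in which hydroxide adds to C4a, the tertiary alkoxide on C3a leaves and deprotonation of the liberated triketone makes the opening irreversible; the C3a–O bond is never broken, so C1' keeps its configuration.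

**Compound list**

1 | cyclopent-2-en-1-one | O=C1C=CCC1 | starting material
2 | isopropenylmagnesium bromide | C=C(C)[Mg]Br | starting material
3 | bromomagnesium (S)-3-(prop-1-en-2-yl)cyclopent-1-en-1-olate | C=C(C)[C@@H]1C=C(O[Mg]Br)CC1 | intermediate
4 | (S)-3-(prop-1-en-2-yl)cyclopent-1-en-1-yl trifluoromethanesulfonate | C=C(C)[C@@H]1C=C(OS(=O)(=O)C(F)(F)F)CC1 | intermediate
5 | (1S)-3-(3-methyl-1,2,4-trioxolan-3-yl)cyclopent-1-en-1-yl trifluoromethanesulfonate (secondary ozonide, mixture at the trioxolane carbon) | CC1(OCOO1)[C@@H]2C=C(OS(=O)(=O)C(F)(F)F)CC2 | intermediate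
6 | (S)-3-acetylcyclopent-1-en-1-yl trifluoromethanesulfonate | CC(=O)[C@@H]1C=C(OS(=O)(=O)C(F)(F)F)CC1 | intermediate
7 | (S)-3-(2-methyl-1,3-dioxolan-2-yl)cyclopent-1-en-1-yl trifluoromethanesulfonate | CC1(OCCO1)[C@@H]2C=C(OS(=O)(=O)C(F)(F)F)CC2 | intermediate
8 | (S)-2-methyl-2-(3-methylcyclopent-2-en-1-yl)-1,3-dioxolane | CC1(OCCO1)[C@@H]2C=C(C)CC2 | intermediate
9 | phloroglucinol | Oc1cc(O)cc(O)c1 | starting material
10 | isovaleryl chloride | CC(C)CC(Cl)=O | starting material
11 | 3-methyl-1-(2,4,6-trihydroxyphenyl)butan-1-one | CC(C)CC(=O)c1c(O)cc(O)cc1O | intermediate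
12 | prenyl bromide | CC(C)=CCBr | starting material
13 | 3,5-dihydroxy-2-(3-methylbutanoyl)-6,6-bis(3-methylbut-2-en-1-yl)cyclohexa-2,4-dien-1-one | CC(C)CC(=O)C1=C(O)C=C(O)C(CC=C(C)C)(CC=C(C)C)C1=O | intermediate
14 | formaldehyde (as paraformaldehyde) | C=O | starting material
15 | 5-hydroxy-2-methylidene-4-(3-methylbutanoyl)-6,6-bis(3-methylbut-2-en-1-yl)cyclohex-4-ene-1,3-dione | C=C1C(=O)C(CC=C(C)C)(CC=C(C)C)C(O)=C(C(=O)CC(C)C)C1=O | intermediate
16 | (1S,3aS,9aR)-6-hydroxy-3a-methyl-1-(2-methyl-1,3-dioxolan-2-yl)-7-(3-methylbutanoyl)-5,5-bis(3-methylbut-2-en-1-yl)-1,2,3,3a,9,9a-hexahydrocyclopenta[b]chromen-8(5H)-one | CC1(OCCO1)[C@H]2CC[C@]3(C)OC4=C(C[C@H]23)C(=O)C(C(=O)CC(C)C)=C(O)C4(CC=C(C)C)CC=C(C)C | intermediate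
17 | (1S,3aS,9aR)-1-acetyl-6-hydroxy-3a-methyl-7-(3-methylbutanoyl)-5,5-bis(3-methylbut-2-en-1-yl)-1,2,3,3a,9,9a-hexahydrocyclopenta[b]chromen-8(5H)-one | CC(=O)[C@H]1CC[C@]2(C)OC3=C(C[C@H]12)C(=O)C(C(=O)CC(C)C)=C(O)C3(CC=C(C)C)CC=C(C)C | intermediate
18 | (1S,3aS,9aR)-6-hydroxy-3a-methyl-7-(3-methylbutanoyl)-5,5-bis(3-methylbut-2-en-1-yl)-1-(prop-1-en-2-yl)-1,2,3,3a,9,9a-hexahydrocyclopenta[b]chromen-8(5H)-one | C=C(C)[C@H]1CC[C@]2(C)OC3=C(C[C@H]12)C(=O)C(C(=O)CC(C)C)=C(O)C3(CC=C(C)C)CC=C(C)C | intermediate
19 | 3,5-dihydroxy-4-{[(1R,2S,5S)-2-hydroxy-2-methyl-5-(prop-1-en-2-yl)cyclopentyl]methyl}-2-(3-methylbutanoyl)-6,6-bis(3-methylbut-2-en-1-yl)cyclohexa-2,4-dien-1-one | C=C(C)[C@H]1CC[C@](C)(O)[C@@H]1CC1=C(O)C(CC=C(C)C)(CC=C(C)C)C(=O)C(C(=O)CC(C)C)=C1O | target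

**Step count and risks**

Total steps: 10. Longest linear sequence: 8 (steps 1–4, then 7–10).

Steps most likely to fail:

1. Step 7. The methylene trione 15 may be captured faster by a second molecule of 13 (methylene-bridged dimer) or by prenyl chains than by 8, and discrimination between the two alkene faces may be incomplete. Fallback: the detour sets out from 13 and comes back at 16. Trione 13 is C-methylated at C4 (MeI, 1 equiv, NaOMe, MeOH) to 3,5-dihydroxy-4-methyl-2-(3-methylbutanoyl)-6,6-bis(3-methylbut-2-en-1-yl)cyclohexa-2,4-dien-1-one F1. Dehydrogenation of its C-methyl group with Ag2O and TEMPO in the presence of 8 generates the same methylene trione 15 without formaldehyde and without free 13, so the dimer pathway is closed, and cycloaddition gives 16.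

2. Step 10. Hydroxide addition to the hindered vinylogous-ester carbon of an already anionic substrate may be slow, and forcing may bring retro-Claisen cleavage of ring A or re-closure on acidification. Fallback: the temporary ring is avoided; the detour sets out from the bromomagnesium enolate 3 of step 1 and from trione 13 and comes back at 19. Enolate 3 is quenched with dimethylmethylideneammonium iodide to give the trans Mannich base (2S,3S)-2-[(dimethylamino)methyl]-3-(prop-1-en-2-yl)cyclopentan-1-one F2. Warming F2 with 13 in toluene releases dimethylamine and forms (R)-2-methylidene-3-(prop-1-en-2-yl)cyclopentan-1-one F3 in the flask. The enol carbon C4 of 13 adds to F3 in a Michael reaction to give 3,5-dihydroxy-2-(3-methylbutanoyl)-6,6-bis(3-methylbut-2-en-1-yl)-4-{[(1R,5S)-2-oxo-5-(prop-1-en-2-yl)cyclopentyl]methyl}cyclohexa-2,4-dien-1-one F4, in which the epimerisable C2' should settle trans to isopropenyl. Excess MeMgBr with CeCl3 (THF, −78 °C) should then add to the ring ketone from the face opposite the C2' side chain, placing the hydroxyl cis to the CH2 bridge and giving 19.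

3. Step 1. Enantioface selection in the copper-catalysed addition to the small, flat cyclopentenone may be insufficient, 1,2-addition may compete, and O-triflation of the magnesium enolate may be incomplete. Fallback: stereochemical purity is secured by a chiral ketal that also serves as the protecting group; the detour sets out from 6 and comes back at 17. Ketone 6, of whatever enantiomeric purity step 1 delivers, is ketalised under TMSOTf with the bis(trimethylsilyl) ether of (1R,2R)-1,2-diphenylethane-1,2-diol. The two diastereomeric ketals are separated by chromatography or crystallisation, keeping (S)-3-[(4R,5R)-2-methyl-4,5-diphenyl-1,3-dioxolan-2-yl]cyclopent-1-en-1-yl trifluoromethanesulfonate F5 and discarding (R)-3-[(4R,5R)-2-methyl-4,5-diphenyl-1,3-dioxolan-2-yl]cyclopent-1-en-1-yl trifluoromethanesulfonate F6. F5 is methylated as in step 4 to (4R,5R)-2-methyl-2-[(S)-3-methylcyclopent-2-en-1-yl]-4,5-diphenyl-1,3-dioxolane F7. F7 replaces 8 in step 7 and should give (1S,3aS,9aR)-6-hydroxy-3a-methyl-1-[(4R,5R)-2-methyl-4,5-diphenyl-1,3-dioxolan-2-yl]-7-(3-methylbutanoyl)-5,5-bis(3-methylbut-2-en-1-yl)-1,2,3,3a,9,9a-hexahydrocyclopenta[b]chromen-8(5H)-one F8, with the bulkier ketal expected to reinforce the facial bias. Acid hydrolysis as in step 8 returns 17.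

**Further compounds**

F1 | step 7 | 3,5-dihydroxy-4-methyl-2-(3-methylbutanoyl)-6,6-bis(3-methylbut-2-en-1-yl)cyclohexa-2,4-dien-1-one | CC(C)CC(=O)C1=C(O)C(C)=C(O)C(CC=C(C)C)(CC=C(C)C)C1=O
F2 | step 10 | (2S,3S)-2-[(dimethylamino)methyl]-3-(prop-1-en-2-yl)cyclopentan-1-one | C=C(C)[C@H]1CCC(=O)[C@@H]1CN(C)C
F3 | step 10 | (R)-2-methylidene-3-(prop-1-en-2-yl)cyclopentan-1-one | C=C(C)[C@H]1CCC(=O)C1=C
F4 | step 10 | 3,5-dihydroxy-2-(3-methylbutanoyl)-6,6-bis(3-methylbut-2-en-1-yl)-4-{[(1R,5S)-2-oxo-5-(prop-1-en-2-yl)cyclopentyl]methyl}cyclohexa-2,4-dien-1-one | C=C(C)[C@H]1CCC(=O)[C@@H]1CC1=C(O)C(CC=C(C)C)(CC=C(C)C)C(=O)C(C(=O)CC(C)C)=C1O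
F5 | step 1 | (S)-3-[(4R,5R)-2-methyl-4,5-diphenyl-1,3-dioxolan-2-yl]cyclopent-1-en-1-yl trifluoromethanesulfonate | CC1(O[C@H](c2ccccc2)[C@@H](c2ccccc2)O1)[C@@H]3C=C(OS(=O)(=O)C(F)(F)F)CC3
F6 | step 1 | (R)-3-[(4R,5R)-2-methyl-4,5-diphenyl-1,3-dioxolan-2-yl]cyclopent-1-en-1-yl trifluoromethanesulfonate | CC1(O[C@H](c2ccccc2)[C@@H](c2ccccc2)O1)[C@H]3C=C(OS(=O)(=O)C(F)(F)F)CC3
F7 | step 1 | (4R,5R)-2-methyl-2-[(S)-3-methylcyclopent-2-en-1-yl]-4,5-diphenyl-1,3-dioxolane | CC1(O[C@H](c2ccccc2)[C@@H](c2ccccc2)O1)[C@@H]3C=C(C)CC3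
F8 | step 1 | (1S,3aS,9aR)-6-hydroxy-3a-methyl-1-[(4R,5R)-2-methyl-4,5-diphenyl-1,3-dioxolan-2-yl]-7-(3-methylbutanoyl)-5,5-bis(3-methylbut-2-en-1-yl)-1,2,3,3a,9,9a-hexahydrocyclopenta[b]chromen-8(5H)-one | CC1(O[C@H](c2ccccc2)[C@@H](c2ccccc2)O1)[C@H]3CC[C@]4(C)OC5=C(C[C@H]34)C(=O)C(C(=O)CC(C)C)=C(O)C5(CC=C(C)C)CC=C(C)C
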